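**Plan**

Locants: oxolane O1, C2 (bears ring A), C3 (bears C9H2OH), C4 (bears the benzylic C7' of ring B), C5 (OCH2); glycerol chain C7'' (carbinol on ring C), C8'' (aryloxy carbon on the 4-O of ring A), C9''.
Retrosynthetic cuts, in this order: C4–H/C7'–H and the two O-benzyl bonds; the ring bond C4–C5; O1–C5; C7'–ring B; C2–C3; C7''–C8'' and the ring A O–CH2 bond of a glycolate.
Forward: the threo arylglycerol aryl ether is built on a ring A bromide (glycolate aldol with the ring C aldehyde), the bromide becomes the aldehyde, the chain C2–C3–C4≡C7' is joined by propargylation, ring B is coupled to C7', O1 is alkylated, and the oxolane, the only ring made, is closed by forming C4–C5; deprotection and hydrogenation finish.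
Enabling feature: C5 is an unsubstituted methylene bonded only to O1 and C4, so it can be carried as an O1–CH2 radical (unmasked from an O1–CH2–CO2H handle) five atoms from the alkyne carbon C4, while ring B on C7' stabilises the vinyl radical; closure is 5-exo-dig and leaves C4 trigonal.
Stereochemistry: C7''/C8'' from one auxiliary-controlled syn-aldol; C3 from a purchased propargylic stereocenter by chirality transfer through an allenylzinc, which sets C2 anti in the same closed transition state; C4 from hydrogenation of C4=C7' anti to the C3 hydroxymethyl group, both alkene isomers converging.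

Key step: step 13

Remark: the geometry of the exocyclic C4=C7' bond made in the key step is left unassigned because both isomers should give the same C4 configuration on hydrogenation; the chiral alkyne acetonide is taken as the catalogue compound derived from D-glyceraldehyde acetonide.
Abbreviations in names: ArB = 4-(benzyloxy)-3-methoxyphenyl; ArA = 4-{[(1S,2S)-1-ArB-1,3-bis(tert-butyldimethylsilyloxy)propan-2-yl]oxy}-3-methoxyphenyl.

**Route**

Step 1
Reactants: 1 4-bromo-2-methoxyphenol; 2 bromoacetic acid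
Product: 3 (4-bromo-2-methoxyphenoxy)acetic acid
Conditions: NaOH, H2O, 100 °C; then HCl to pH 1
Reagents that add atoms: none
Why: Williamson ether synthesis, in which the phenoxide displaces bromide from bromoacetate by SN2 and no stereocenter is involved.

Step 2
Reactants: 3 (4-bromo-2-methoxyphenoxy)acetic acid; 4 (R)-4-benzyl-1,3-oxazolidin-2-one
Product: 6 (R)-4-benzyl-3-[(4-bromo-2-methoxyphenoxy)acetyl]-1,3-oxazolidin-2-one, via mixed pivalic anhydride 5 (not isolated)
Conditions: t-BuCOCl, Et3N, THF, −20 °C; then 4, LiCl, rt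
Reagents that add atoms: none
Why: N-acylation of the oxazolidinone through the mixed anhydride is the standard entry to glycolate imides and creates no stereocenter.

Step 3
Reactants: 6 (R)-4-benzyl-3-[(4-bromo-2-methoxyphenoxy)acetyl]-1,3-oxazolidin-2-one; 7 4-(benzyloxy)-3-methoxybenzaldehyde
Product: 9 (R)-4-benzyl-3-[(2R,3S)-3-[4-(benzyloxy)-3-methoxyphenyl]-2-(4-bromo-2-methoxyphenoxy)-3-hydroxypropanoyl]-1,3-oxazolidin-2-one, via Z-boron enolate 8 (not isolated)
Conditions: Bu2BOTf, i-Pr2NEt, CH2Cl2, −78 to 0 °C; then 7, −78 to 0 °C; H2O2, pH 7 buffer, MeOH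
Reagents that add atoms: none
Why: Evans syn-aldol reaction, in which the Z-dibutylboron enolate adds through a closed Zimmerman–Traxler chair on the face away from the auxiliary benzyl group, so C8'' and C7'' should be set together as the (2R,3S) syn (threo) pair.

Step 4
Reactants: 9 the aldol adduct
Product: 10 (1S,2S)-1-[4-(benzyloxy)-3-methoxyphenyl]-2-(4-bromo-2-methoxyphenoxy)propane-1,3-diol
Conditions: LiBH4, MeOH (1 equiv), THF, 0 °C
Reagents that add atoms: none
Why: reductive cleavage of the N-acyl oxazolidinone by LiBH4 turns the imide carbonyl into C9''H2OH, leaves both stereocenters untouched and returns the auxiliary.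

Step 5
Reactants: 10 the diol
Product: 11 (1S,2S)-1-[4-(benzyloxy)-3-methoxyphenyl]-2-(4-bromo-2-methoxyphenoxy)-1,3-bis(tert-butyldimethylsilyloxy)propane
Conditions: TBSOTf, 2,6-lutidine, CH2Cl2, 0 °C
Reagents that add atoms: tert-butyldimethylsilyl trifluoromethanesulfonate, CC(C)(C)[Si](C)(C)OS(=O)(=O)C(F)(F)F
Why: O-silylation with a silyl triflate masks both hydroxyls against the organolithium, hydride-base and radical steps that follow, without touching a stereocenter.

Step 6
Reactants: 11 the bis-silyl ether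
Product: 13 4-{[(1S,2S)-1-[4-(benzyloxy)-3-methoxyphenyl]-1,3-bis(tert-butyldimethylsilyloxy)propan-2-yl]oxy}-3-methoxybenzaldehyde (ArA-CHO), via aryllithium 12 (not isolated)
Conditions: n-BuLi, THF, −78 °C; then DMF; aq NH4Cl
Reagents that add atoms: N,N-dimethylformamide, CN(C)C=O
Why: bromine–lithium exchange followed by Bouveault formylation converts the aryl bromide into the aldehyde at a temperature where silyl and benzyl ethers are inert.

Step 7
Reactants: 14 (S)-4-ethynyl-2,2-dimethyl-1,3-dioxolane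
Product: 15 (S)-but-3-yne-1,2-diol
Conditions: AcOH/H2O 4:1, 40 °C
Reagents that add atoms: none
Why: acid-catalysed acetal hydrolysis frees the diol, and the propargylic stereocenter is not the acetal carbon and so is not at risk.

Step 8
Reactants: 15 (S)-but-3-yne-1,2-diol
Product: 16 (S)-1-(triisopropylsilyloxy)but-3-yn-2-ol
Conditions: TIPSCl, imidazole, CH2Cl2, 0 °C
Reagents that add atoms: chlorotriisopropylsilane, CC(C)[Si](Cl)(C(C)C)C(C)C
Why: sterically controlled mono-silylation occurs at the primary hydroxyl, and the triisopropylsilyl group is chosen because it should not migrate to the neighbouring alkoxide in step 12.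

Step 9
Reactants: 16 (S)-1-(triisopropylsilyloxy)but-3-yn-2-ol
Product: 17 (S)-1-(triisopropylsilyloxy)but-3-yn-2-yl methanesulfonate
Conditions: MsCl, Et3N, CH2Cl2, −78 °C
Reagents that add atoms: methanesulfonyl chloride, CS(=O)(=O)Cl
Why: O-sulfonylation takes place at oxygen with retention and provides the leaving group for allenylmetal formation.

Step 10
Reactants: 13 ArA-CHO; 17 the propargylic mesylate
Product: 19 (1S,2R)-1-ArA-2-[(triisopropylsilyloxy)methyl]but-3-yn-1-ol, via allenylzinc 18 (not isolated)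
Conditions: Pd(OAc)2 (5 mol %), PPh3 (5 mol %), Et2Zn (3 equiv), THF, −78 to −20 °C
Reagents that add atoms: none
Why: Marshall–Tamaru propargylation, in which zerovalent palladium opens the mesylate by anti SN2' attack, transmetalation gives the configurationally defined allenylzinc 18, and its SE2' addition through a closed six-membered transition state should transfer the purchased stereocenter to C3 with net inversion (R) and place the aryl group anti to the silyloxymethyl group, setting C2 (S).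

Step 11
Reactants: 19 the homopropargylic alcohol; 20 1-(benzyloxy)-4-bromo-2-methoxybenzene
Product: 21 (1S,2R)-1-ArA-4-ArB-2-[(triisopropylsilyloxy)methyl]but-3-yn-1-ol
Conditions: Pd(PhCN)2Cl2 (3 mol %), P(t-Bu)3·HBF4 (6 mol %), CuI (2 mol %), i-Pr2NH, dioxane, rt
Reagents that add atoms: none
Why: Sonogashira coupling of the terminal alkyne with the electron-rich aryl bromide under bulky-phosphine conditions at room temperature installs ring B on C7' and tolerates the free secondary alcohol.

Step 12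
Reactants: 21 the aryl alkynol; 2 bromoacetic acid
Product: 22 {[(1S,2R)-1-ArA-4-ArB-2-[(triisopropylsilyloxy)methyl]but-3-yn-1-yl]oxy}acetic acid
Conditions: NaH (3 equiv), THF, 0 °C to rt; then cold 0.5 M HCl to pH 4
Reagents that add atoms: none
Why: Williamson ether synthesis on the sodium alkoxide of the only free hydroxyl attaches the future C5 to O1 as an α-alkoxy acid, the carboxyl group being a temporary handle that leaves as CO2 in step 13.

Step 13
Reactants: 22 the α-alkoxy acid
Product: 26 (2S,3R)-2-ArA-4-(ArB-methylidene)-3-[(triisopropylsilyloxy)methyl]oxolane (E/Z mixture), via Barton ester 23 (not isolated), via alkoxymethyl radical 24 (not isolated), via vinyl radical 25 (not isolated)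
Conditions: 1-hydroxypyridine-2(1H)-thione, DCC, DMAP (cat.), CH2Cl2, 0 °C, dark; filter; then slow addition to Bu3SnH, AIBN, PhH, 80 °C, high dilution
Reagents that add atoms: none
Why: Bu3Sn• attacks the thiocarbonyl sulfur of ester 23, the acyloxy radical loses CO2 to give the O1-bound methylene radical 24, this adds to the proximal alkyne carbon C4, and the α-aryl vinyl radical 25 is reduced by Bu3SnH. The closest known reaction type is the Barton reductive decarboxylation combined with the 5-exo cyclisation of alkoxymethyl radicals onto alkenes and alkynes. The oxolane closes in the 5-exo-dig mode (C5 onto C4), which should be favoured over 6-endo-dig by the geometry of the 3-oxahex-5-ynyl radical and by the stabilisation that ring B gives to the radical at C7'. No new stereocenter is formed, because C4 is deliberately left trigonal, C2 and C3 are spectators, and the alkene geometry is of no consequence. The selectivity needed is ring closure before hydrogen transfer to 24, which the short ether tether, the aryl-activated alkyne and the low stationary concentration of Bu3SnH should secure.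

Step 14
Reactants: 26 the benzylidene oxolane
Product: 27 {(2S,3R)-4-{[4-(benzyloxy)-3-methoxyphenyl]methylidene}-2-[4-{[(1S,2S)-1-[4-(benzyloxy)-3-methoxyphenyl]-1,3-dihydroxypropan-2-yl]oxy}-3-methoxyphenyl]oxolan-3-yl}methanol (E/Z mixture)
Conditions: TBAF, THF, 0 °C to rt
Reagents that add atoms: none
Why: fluoride-induced desilylation removes all three silyl groups while the phenols are still benzylated, so that no phenoxide able to form a quinone methide is exposed to base.

Step 15
Reactants: 27 the triol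
Product: 28 (1S,2S)-1-(4-hydroxy-3-methoxyphenyl)-2-{4-[(2S,3R,4R)-4-(4-hydroxy-3-methoxybenzyl)-3-(hydroxymethyl)oxolan-2-yl]-2-methoxyphenoxy}propane-1,3-diol (target CNP0226724.1)
Conditions: H2 (1 atm), 10% Pd/C, EtOAc/EtOH, rt
Reagents that add atoms: none
Why: heterogeneous catalytic hydrogenation with hydrogenolysis of the two aryl benzyl ethers, in which H2 should add to the exocyclic C4=C7' bond from the face opposite the adjacent C3 hydroxymethyl group for either alkene isomer, placing the benzyl group cis to C9 (4R) as in closely related 2-aryl-4-benzylidene-3-(hydroxymethyl)oxolanes.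

**Compound list**

1 | 4-bromo-2-methoxyphenol | COc1cc(Br)ccc1O | starting material
2 | bromoacetic acid | OC(=O)CBr | starting material
3 | (4-bromo-2-methoxyphenoxy)acetic acid | COc1cc(Br)ccc1OCC(=O)O | intermediate
4 | (R)-4-benzyl-1,3-oxazolidin-2-one | O=C1N[C@H](Cc2ccccc2)CO1 | starting material
5 | (4-bromo-2-methoxyphenoxy)acetic pivalic anhydride | COc1cc(Br)ccc1OCC(=O)OC(=O)C(C)(C)C | intermediate
6 | (R)-4-benzyl-3-[(4-bromo-2-methoxyphenoxy)acetyl]-1,3-oxazolidin-2-one | COc1cc(Br)ccc1OCC(=O)N1[C@H](Cc2ccccc2)COC1=O | intermediate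
7 | 4-(benzyloxy)-3-methoxybenzaldehyde | COc1cc(C=O)ccc1OCc1ccccc1 | starting material
8 | Z-dibutylboron enolate of 6 | COc1cc(Br)ccc1O/C=C(\OB(CCCC)CCCC)N1[C@H](Cc2ccccc2)COC1=O | intermediate
9 | (R)-4-benzyl-3-[(2R,3S)-3-[4-(benzyloxy)-3-methoxyphenyl]-2-(4-bromo-2-methoxyphenoxy)-3-hydroxypropanoyl]-1,3-oxazolidin-2-one | COc1cc(Br)ccc1O[C@@H](C(=O)N1[C@H](Cc2ccccc2)COC1=O)[C@@H](O)c1ccc(OCc2ccccc2)c(OC)c1 | intermediate
10 | (1S,2S)-1-[4-(benzyloxy)-3-methoxyphenyl]-2-(4-bromo-2-methoxyphenoxy)propane-1,3-diol | COc1cc(Br)ccc1O[C@@H](CO)[C@@H](O)c1ccc(OCc2ccccc2)c(OC)c1 | intermediate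
11 | (1S,2S)-1-[4-(benzyloxy)-3-methoxyphenyl]-2-(4-bromo-2-methoxyphenoxy)-1,3-bis(tert-butyldimethylsilyloxy)propane | COc1cc(Br)ccc1O[C@@H](CO[Si](C)(C)C(C)(C)C)[C@@H](O[Si](C)(C)C(C)(C)C)c1ccc(OCc2ccccc2)c(OC)c1 | intermediate
12 | aryllithium from 11 (Li in place of Br) | COc1cc([Li])ccc1O[C@@H](CO[Si](C)(C)C(C)(C)C)[C@@H](O[Si](C)(C)C(C)(C)C)c1ccc(OCc2ccccc2)c(OC)c1 | intermediate
13 | 4-{[(1S,2S)-1-[4-(benzyloxy)-3-methoxyphenyl]-1,3-bis(tert-butyldimethylsilyloxy)propan-2-yl]oxy}-3-methoxybenzaldehyde | COc1cc(C=O)ccc1O[C@@H](CO[Si](C)(C)C(C)(C)C)[C@@H](O[Si](C)(C)C(C)(C)C)c1ccc(OCc2ccccc2)c(OC)c1 | intermediate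
14 | (S)-4-ethynyl-2,2-dimethyl-1,3-dioxolane | C#C[C@H]1COC(C)(C)O1 | starting material
15 | (S)-but-3-yne-1,2-diol | C#C[C@H](O)CO | intermediate
16 | (S)-1-(triisopropylsilyloxy)but-3-yn-2-ol | C#C[C@H](O)CO[Si](C(C)C)(C(C)C)C(C)C | intermediate
17 | (S)-1-(triisopropylsilyloxy)but-3-yn-2-yl methanesulfonate | C#C[C@H](OS(C)(=O)=O)CO[Si](C(C)C)(C(C)C)C(C)C | intermediate
18 | ethyl[(Sa)-4-(triisopropylsilyloxy)buta-1,2-dien-1-yl]zinc | [H]C([Zn]CC)=[C@]=C([H])CO[Si](C(C)C)(C(C)C)C(C)C | intermediate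
19 | (1S,2R)-1-ArA-2-[(triisopropylsilyloxy)methyl]but-3-yn-1-ol | O[C@H](c1ccc(O[C@@H](CO[Si](C)(C)C(C)(C)C)[C@@H](O[Si](C)(C)C(C)(C)C)c2ccc(OCc3ccccc3)c(OC)c2)c(OC)c1)[C@H](C#C)CO[Si](C(C)C)(C(C)C)C(C)C | intermediate
20 | 1-(benzyloxy)-4-bromo-2-methoxybenzene | COc1cc(Br)ccc1OCc1ccccc1 | starting material
21 | (1S,2R)-1-ArA-4-ArB-2-[(triisopropylsilyloxy)methyl]but-3-yn-1-ol | O[C@H](c1ccc(O[C@@H](CO[Si](C)(C)C(C)(C)C)[C@@H](O[Si](C)(C)C(C)(C)C)c2ccc(OCc3ccccc3)c(OC)c2)c(OC)c1)[C@H](C#Cc1ccc(OCc2ccccc2)c(OC)c1)CO[Si](C(C)C)(C(C)C)C(C)C | intermediate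
22 | {[(1S,2R)-1-ArA-4-ArB-2-[(triisopropylsilyloxy)methyl]but-3-yn-1-yl]oxy}acetic acid | OC(=O)CO[C@H](c1ccc(O[C@@H](CO[Si](C)(C)C(C)(C)C)[C@@H](O[Si](C)(C)C(C)(C)C)c2ccc(OCc3ccccc3)c(OC)c2)c(OC)c1)[C@H](C#Cc1ccc(OCc2ccccc2)c(OC)c1)CO[Si](C(C)C)(C(C)C)C(C)C | intermediate
23 | 2-thioxopyridin-1(2H)-yl ester of 22 | S=C1C=CC=CN1OC(=O)CO[C@H](c1ccc(O[C@@H](CO[Si](C)(C)C(C)(C)C)[C@@H](O[Si](C)(C)C(C)(C)C)c2ccc(OCc3ccccc3)c(OC)c2)c(OC)c1)[C@H](C#Cc1ccc(OCc2ccccc2)c(OC)c1)CO[Si](C(C)C)(C(C)C)C(C)C | intermediate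
24 | O1-bound methylene radical (22 minus CO2H) | [CH2]O[C@H](c1ccc(O[C@@H](CO[Si](C)(C)C(C)(C)C)[C@@H](O[Si](C)(C)C(C)(C)C)c2ccc(OCc3ccccc3)c(OC)c2)c(OC)c1)[C@H](C#Cc1ccc(OCc2ccccc2)c(OC)c1)CO[Si](C(C)C)(C(C)C)C(C)C | intermediate
25 | cyclised vinyl radical (radical at C7') | COc1cc([C]=C2CO[C@H](c3ccc(O[C@@H](CO[Si](C)(C)C(C)(C)C)[C@@H](O[Si](C)(C)C(C)(C)C)c4ccc(OCc5ccccc5)c(OC)c4)c(OC)c3)[C@H]2CO[Si](C(C)C)(C(C)C)C(C)C)ccc1OCc1ccccc1 | intermediate
26 | (2S,3R)-2-ArA-4-(ArB-methylidene)-3-[(triisopropylsilyloxy)methyl]oxolane, E/Z mixture | COc1cc(C=C2CO[C@H](c3ccc(O[C@@H](CO[Si](C)(C)C(C)(C)C)[C@@H](O[Si](C)(C)C(C)(C)C)c4ccc(OCc5ccccc5)c(OC)c4)c(OC)c3)[C@H]2CO[Si](C(C)C)(C(C)C)C(C)C)ccc1OCc1ccccc1 | intermediate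
27 | triol from 26 (all silyl groups removed), E/Z mixture | COc1cc(C=C2CO[C@H](c3ccc(O[C@@H](CO)[C@@H](O)c4ccc(OCc5ccccc5)c(OC)c4)c(OC)c3)[C@H]2CO)ccc1OCc1ccccc1 | intermediate
28 | (1S,2S)-1-(4-hydroxy-3-methoxyphenyl)-2-{4-[(2S,3R,4R)-4-(4-hydroxy-3-methoxybenzyl)-3-(hydroxymethyl)oxolan-2-yl]-2-methoxyphenoxy}propane-1,3-diol | COc1cc(C[C@H]2CO[C@H](c3ccc(O[C@@H](CO)[C@@H](O)c4ccc(O)c(OC)c4)c(OC)c3)[C@H]2CO)ccc1O | target

Total step count: 15. Longest linear sequence: 12 steps (steps 1–6 and 10–15).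

**Steps most likely to fail**

Step 13 (key step). The radical 24 may take a hydrogen atom before it cyclises, the stannyl radical may add to the aryl alkyne, or the vinyl radical may be trapped by the thiocarbonyl group of unreacted ester. The fallback replaces the radical by a polar ring closure on the same bond. It sets out from 21, which is O-alkylated with ICH2SnBu3 (KH, THF) to give the (tributylstannyl)methyl ether of 21 F1. Tin–lithium exchange (n-BuLi, THF, −78 °C) and warming to about −50 °C should bring about 5-exo-dig carbolithiation of the aryl alkyne, at a temperature where α-alkoxymethyllithiums of the benzyloxymethyl type do not yet undergo Wittig rearrangement. A methanol quench returns the route at 26, as one alkene isomer, which is immaterial.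

Step 10. With an aromatic aldehyde the preference for the anti adduct may be only moderate, and the propargylzinc tautomer may lose silanolate by β-elimination. The fallback replaces the propargylation by an aldol reaction and sets out from 13. A MgCl2-catalysed anti-aldol reaction (MgCl2, Et3N, Me3SiCl, EtOAc) is run with (S)-4-benzyl-3-[3-(triisopropylsilyloxy)propanoyl]-1,3-oxazolidin-2-one F2, which is to be made from (S)-4-benzyl-1,3-oxazolidin-2-one and 3-(triisopropylsilyloxy)propanoic acid. The chelated enolate should give the anti-aldol trimethylsilyl ether F3 with the C2/C3 configuration of 19. LiBH4 reduces it to the primary alcohol F4, and Dess–Martin periodinane oxidises that to the aldehyde F5. Ohira–Bestmann homologation (dimethyl (1-diazo-2-oxopropyl)phosphonate, K2CO3, MeOH), which also cleaves the trimethylsilyl ether, returns the route at 19.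

Step 15. Facial discrimination may be insufficient, the double bond may migrate into the ring before reduction (loss of the C3 configuration), or the allylic C5–O1, benzylic C2–O1 or C7''–O bonds may be hydrogenolysed. The fallback separates alkene reduction from debenzylation and sets out from 26. Metal-hydride hydrogen-atom-transfer hydrogenation (Mn(dpm)3, PhSiH3, t-BuOOH, i-PrOH) should deliver the hydrogen atom to C4 anti to the bulky silyloxymethyl group, with no hydrogenolysis pathway, and give the saturated silyl-protected oxolane F6. TBAF then gives the bis-benzyl ether of the target F7, and transfer hydrogenolysis (Pd(OH)2/C, cyclohexa-1,4-diene, EtOH) returns the route at 28.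

**Further compounds**

F1 | step 13 | (tributylstannyl)methyl ether of 21 | CCCC[Sn](CCCC)(CCCC)CO[C@H](c1ccc(O[C@@H](CO[Si](C)(C)C(C)(C)C)[C@@H](O[Si](C)(C)C(C)(C)C)c2ccc(OCc3ccccc3)c(OC)c2)c(OC)c1)[C@H](C#Cc1ccc(OCc2ccccc2)c(OC)c1)CO[Si](C(C)C)(C(C)C)C(C)C
F2 | step 10 | (S)-4-benzyl-3-[3-(triisopropylsilyloxy)propanoyl]-1,3-oxazolidin-2-one | CC(C)[Si](OCCC(=O)N1[C@@H](Cc2ccccc2)COC1=O)(C(C)C)C(C)C
F3 | step 10 | (S)-4-benzyl-3-[(2R,3S)-3-ArA-2-[(triisopropylsilyloxy)methyl]-3-(trimethylsilyloxy)propanoyl]-1,3-oxazolidin-2-one | C[Si](C)(C)O[C@H](c1ccc(O[C@@H](CO[Si](C)(C)C(C)(C)C)[C@@H](O[Si](C)(C)C(C)(C)C)c2ccc(OCc3ccccc3)c(OC)c2)c(OC)c1)[C@H](C(=O)N1[C@@H](Cc2ccccc2)COC1=O)CO[Si](C(C)C)(C(C)C)C(C)C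
F4 | step 10 | primary alcohol from reduction of F3 (3-ArA-2-[(triisopropylsilyloxy)methyl]-3-(trimethylsilyloxy)propan-1-ol) | C[Si](C)(C)O[C@H](c1ccc(O[C@@H](CO[Si](C)(C)C(C)(C)C)[C@@H](O[Si](C)(C)C(C)(C)C)c2ccc(OCc3ccccc3)c(OC)c2)c(OC)c1)[C@H](CO)CO[Si](C(C)C)(C(C)C)C(C)C
F5 | step 10 | aldehyde from oxidation of F4 | C[Si](C)(C)O[C@H](c1ccc(O[C@@H](CO[Si](C)(C)C(C)(C)C)[C@@H](O[Si](C)(C)C(C)(C)C)c2ccc(OCc3ccccc3)c(OC)c2)c(OC)c1)[C@H](C=O)CO[Si](C(C)C)(C(C)C)C(C)C
F6 | step 15 | (2S,3R,4R)-2-ArA-4-(ArB-methyl)-3-[(triisopropylsilyloxy)methyl]oxolane | COc1cc(C[C@H]2CO[C@H](c3ccc(O[C@@H](CO[Si](C)(C)C(C)(C)C)[C@@H](O[Si](C)(C)C(C)(C)C)c4ccc(OCc5ccccc5)c(OC)c4)c(OC)c3)[C@H]2CO[Si](C(C)C)(C(C)C)C(C)C)ccc1OCc1ccccc1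
F7 | step 15 | bis-benzyl ether of the target (both phenols benzylated) | COc1cc(C[C@H]2CO[C@H](c3ccc(O[C@@H](CO)[C@@H](O)c4ccc(OCc5ccccc5)c(OC)c4)c(OC)c3)[C@H]2CO)ccc1OCc1ccccc1
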